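# Proposed total synthesis of CNP0380368.2 (29) by a chelation-controlled samarium Barbier ring closure

## The problem

CNP0380368.2 (29) is a C41 carotenoid: a lycopene-type open end and an all-E chain of ten conjugated double bonds terminate in a fully substituted cyclopentane. The ring is numbered here C1 (CH carrying Cq, the carbon of the CMe2OMe group), C2 and C3 (CH2), C4 (the tertiary carbinol C(OH)Me) and C5 (CH carrying chain carbon C7). The chain runs C7 to C15 and, by carotenoid convention, C15' back to C1'.

Three contiguous stereocentres must be set: C1 (R), C4 (R) and C5 (S). Cq and C7 are trans, and the hydroxyl is cis to C7. C1 is the natural anchor: its substituent can send a new bond at C5 to the opposite face, and the oxygenated carbon C7 on C5 can then direct the carbinol centre C4. The chain has no stereocentre and needs only E geometry.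

Three groups limit the conditions:
- the polyene (light, oxygen, acid, electrophiles);
- the tertiary methyl ether at Cq, which ionises under strong acid;
- the tertiary alcohol at C4, which is β to C7 and invites retro-aldol cleavage or elimination whenever C7 is a carbonyl carbon under base.

The ring is therefore finished early and the chain attached last, through C7 at the aldehyde level with the C4 oxygen masked. The feature that decides the ring construction is the bond C3–C4. The carbinol C4 is joined to an unfunctionalised methylene, so in an open chain both carbons are electrophiles (a methyl ketone and a primary iodide) and only a reductive, polarity-reversing union joins them. The oxygen on C7, β to that ketone, is placed to form a six-membered chelate with the metal and so to control the new centre.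

## Retrosynthesis

**Chain, C11=C12.** Target 29 is traced to its triethylsilyl ether 28, so that the last operation is a fluoride desilylation that a polyene tolerates. In 28 the chain is cut at C11=C12, giving the C15 dienal 18 (ring plus C7–C11) and the C25 ylide 27, made in the flask from phosphonium salt 26.
- A cut at C7=C8 would pit the α-branched, base-sensitive aldehyde 13 against a long polyenyl ylide with poor E control next to the ring.
- A central cut at C15=C15' would need the ring half as a phosphonium salt, and such salts are made under acid that the tertiary ether and the silyl ether would not survive.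
- The chosen cut keeps the acid-sensitive half as the aldehyde and lets the hydrocarbon half carry the phosphorus.
- The forward Wittig reaction may give an E/Z mixture at the hindered disubstituted C11=C12 bond, because that bond equilibrates thermally to E.

**The C25 half.** Salt 26 goes back through alcohol 25 to the C25 aldehyde 24. 24 is cut at C11'=C12' into the symmetrical C10 dialdehyde 22 and the C15 ylide 23 (from salt 21). 21 comes from pseudoionone 19 by vinyl addition (alcohol 20) and phosphine capture with allylic transposition. Both 19 and 22 are commercial and bring every trisubstituted double bond of this half except C9'=C10' with its geometry. The forward sequence only has to olefinate one formyl group of 22.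

**C7=C8 and the oxidation level of C7.** Dienal 18 is simplified through alcohol 17 and ester 16 to the ring aldehyde 13 and the commercial C5 phosphonate 14 (anion 15). A stabilised vinylogous phosphonate is chosen over a C5 phosphonium ylide because it gives the E alkene next to the ring and is a weaker base. 13 comes from alcohol 12, silyl ether 11 and the cyclopentanol 10. The order is fixed by the retro-aldol risk: the tertiary hydroxyl is silylated (11) before C7 is unmasked (12) and oxidised (13).

**Ring, C3–C4 (key disconnection).** Cyclopentanol 10 is opened between C3 and C4 to the iodo ketone 9.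
- Cuts at C4–C5 (aldol) or C1–C5 would need extra activating groups. The C3–C4 cut needs none and leaves an open chain whose two stereocentres are adjacent and easily set.
- The forward reaction is a samarium diiodide Barbier cyclisation. It must choose one face of the ketone, and the benzyl ether on C7 is retained as the donor for a samarium chelate.
- HMPA is left out for the same reason: it would saturate the metal and break the chelate. An iron additive gives the rate instead.

**The open chain.** Iodide 9 comes from alcohol 8, and 8 from the δ-lactone 7 by addition of one methyl group (C4–CH3 bond). Lactone 7 is cut at C5–C7 into the lactone 5 (as enolate 6) and benzyl chloromethyl ether; a ring enolate is used because the C1 substituent then shields one face and the anti relation C1/C5 follows. 5 comes from the isopropenyl lactone 3 by Markovnikov addition of methanol (via mercurial 4). 3 is cut at C1–Cq into 5,6-dihydro-2H-pyran-2-one 1 and isopropenylboronate 2, joined by an asymmetric conjugate addition that sets C1, the only centre set by a reagent.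

## Roads not taken

**Alternative 1:** The cut is C4–C5 with a temporary bond from the C4 oxygen to C7.
- Key step: the keto acid (R)-3-(2-methoxypropan-2-yl)-6-oxoheptanoic acid A1 would be activated with tosyl chloride, iPr2NEt and LiCl in the presence of 4-pyrrolidinopyridine. The acylammonium enolate adds through C5 to the ketone C4 and the aldolate acylates at C7, giving the cis-fused β-lactone A2 (2-(2-methoxypropan-2-yl)-5-methyl-6-oxabicyclo[3.2.0]heptan-7-one).
- Merits: A1 is a few operations from a p-menthane alcohol of the chiral pool, so the ring is reached in fewer steps than 10. The cis relation of the C4 oxygen and C7 is enforced by the four-membered ring, not by a chelate.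
- Weak points: C5 and C4 are both set in one transition state, with the bulky CMe2OMe group next to the nucleophilic carbon and a methyl ketone as acceptor. β-Lactones of tertiary alcohols lose CO2 on warming. Reductive opening of A2 leaves two free hydroxyl groups that must then be told apart.
- Comparison: this road is shorter to the ring and geometrically safer at C4. The chosen plan sets against it a C1 centre fixed by a catalyst whose antipode is equally available, so it does not depend on the optical purity of a terpene feedstock. It also sets C5 in a separate, dependable lactone alkylation, and its ring product 10 has its two oxygens already differentiated.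

**Alternative 2:** The cut is C1–C2, seen as a ring contraction.
- Key step: the cyclohexyl mesylate A3 (mesylate trans to the silyloxymethyl arm, gem-dimethyl carbon Cq in the ring) would be heated in methanol–hexafluoroisopropanol with 2,6-lutidine. The ring bond Cq–C2, antiperiplanar to the leaving group, migrates to C1 with inversion and methanol captures the cation at Cq, giving the bis-silyl ether A4.
- Merits: ring size, the C1 configuration and the methyl ether arise in one stereospecific step, without mercury and without a facial-selectivity question at C1.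
- Weak points: A3 needs three stereocentres on a cyclohexane that has no cheap chiral-pool relative. Elimination, methyl or hydride shifts, proton loss from the Cq cation and solvolytic loss of the tertiary silyl ether all compete in an ionising medium.
- Comparison: it is better in the stereospecific origin of C1. The chosen plan answers with a much shorter path to its cyclisation substrate and with steps whose side reactions are fewer and easier to suppress.

**Alternative 3:** The cut is C1–C5, patterned on the likely biogenesis.
- Key step: Sc(OTf)3 in methanol–hexafluoroisopropanol would activate the epoxide A5, which must be the neryl-type (Z-derived) isomer for the hydroxyl to end cis to C7. Alkene carbon C1 attacks the allylic epoxide carbon C5 with inversion and methanol captures the cation at Cq, giving the iodovinyl cyclopentanol A6.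
- Merits: three stereocentres and the ether are made in one step from a substrate a few steps from an allylic alcohol by asymmetric epoxidation. A6 could be cross-coupled directly to a polyene at C8, which avoids the β-hydroxy aldehyde altogether.
- Weak points: the alkene must attack the secondary allylic carbon while the tertiary epoxide carbon C4 ionises more easily. Direct methanolysis of the activated epoxide, Meinwald-type shifts and proton loss from Cq compete. The C1 configuration rests on a small conformational preference between two folded transition states.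
- Comparison: in step count and convergence this road is clearly better if the cyclisation is selective. The chosen plan sets against it that each stereocentre is made in a separate operation with a known control element, and that no step has several low-barrier competitors.

Key step: step 6

## Route

Remarks on the chemistry:
- 8 is drawn as the open-chain hydroxy ketone; any cyclic hemiketal in equilibrium with it reacts through the same open form.
- Commercial 14 is an E/Z mixture whose anion equilibrates; the E isomer is drawn.
- Compounds 24 to 29 are handled under argon in dim light.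

Step 1
Reactants: 1 5,6-dihydro-2H-pyran-2-one; 2 isopropenylboronic acid pinacol ester
Product: 3 (R)-4-(prop-1-en-2-yl)tetrahydro-2H-pyran-2-one
Conditions: 2 (2 equiv), [RhCl(C2H4)2]2 (2.5 mol %), (R)-BINAP (5.5 mol %), aq KOH (0.2 equiv), 1,4-dioxane–H2O 10:1, 60 °C
Reagents that add atoms: none
Why: Rhodium-catalysed asymmetric 1,4-addition of an alkenylboron reagent to a cyclic enoate (Hayashi–Miyaura reaction); the ethylene precatalyst avoids a diene-bound rhodium species that would give racemic background addition, and (R)-BINAP is expected, by the facial model that holds for cyclic enones and unsaturated lactones, to give the (R) centre that becomes C1 (sense to be confirmed on the first batch).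

Step 2
Reactants: 3 (R)-4-(prop-1-en-2-yl)tetrahydro-2H-pyran-2-one
Product: 5 (R)-4-(2-methoxypropan-2-yl)tetrahydro-2H-pyran-2-one, via the acetoxymercurio adduct 4 (not isolated)
Conditions: Hg(OAc)2 (1.1 equiv), MeOH, rt; then NaBH4, aq NaOH, 0 °C, 10 min; aq HCl to pH 3
Reagents that add atoms: methanol, CO
Why: Markovnikov alkoxymercuration–demercuration of a 1,1-disubstituted alkene puts the methoxy group on the tertiary carbon Cq without the cation rearrangement or elimination that protic acid would risk; the short basic demercuration is followed by acidification, which re-closes any opened lactone, and C1 is not touched.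

Step 3
Reactants: 5 (R)-4-(2-methoxypropan-2-yl)tetrahydro-2H-pyran-2-one
Product: 7 (3R,4R)-3-[(benzyloxy)methyl]-4-(2-methoxypropan-2-yl)tetrahydro-2H-pyran-2-one, via lithium lactone enolate 6 (not isolated)
Conditions: LiN(iPr)2 (1.1 equiv), THF, −78 °C; then BnOCH2Cl, −78 → −40 °C
Reagents that add atoms: benzyl chloromethyl ether, ClCOCc1ccccc1
Why: Alkylation of a δ-lactone enolate; the electrophile approaches the face opposite the bulky CMe2OMe group on the neighbouring carbon C1, so the C5–C7 bond forms trans to Cq and sets C5.

Step 4
Reactants: 7 (3R,4R)-3-[(benzyloxy)methyl]-4-(2-methoxypropan-2-yl)tetrahydro-2H-pyran-2-one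
Product: 8 (3R,4R)-3-[(benzyloxy)methyl]-6-hydroxy-4-(2-methoxypropan-2-yl)hexan-2-one
Conditions: MeLi (1.05 equiv), THF, −78 °C; aq NH4Cl at −78 °C
Reagents that add atoms: methyllithium, [Li]C
Why: Mono-addition of methyllithium to a δ-lactone; the lithium hemiketal alkoxide persists at −78 °C and releases the methyl ketone only on quenching, which holds back a second addition, and because the adduct is not an enolate neither C5 nor the β-benzyloxy group is endangered.

Step 5
Reactants: 8 (3R,4R)-3-[(benzyloxy)methyl]-6-hydroxy-4-(2-methoxypropan-2-yl)hexan-2-one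
Product: 9 (3R,4R)-3-[(benzyloxy)methyl]-6-iodo-4-(2-methoxypropan-2-yl)hexan-2-one
Conditions: I2, PPh3, imidazole, CH2Cl2, 0 °C → rt; used at once
Reagents that add atoms: iodine, [I][I]
Why: Appel-type iodination of the primary alcohol through its alkoxyphosphonium iodide; the nearly neutral medium spares the ketone α-centre C5 from epimerisation and the β-benzyloxy group from elimination.

Step 6
Reactants: 9 (3R,4R)-3-[(benzyloxy)methyl]-6-iodo-4-(2-methoxypropan-2-yl)hexan-2-one
Product: 10 (1R,2R,3R)-2-[(benzyloxy)methyl]-3-(2-methoxypropan-2-yl)-1-methylcyclopentan-1-ol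
Conditions: SmI2 (2.5 equiv), Fe(dbm)3 (2 mol %, dbm = dibenzoylmethanate), THF, −78 °C → rt; aq potassium sodium tartrate
Reagents that add atoms: none
Why: Samarium diiodide, helped by the iron additive, transfers an electron to the carbon–iodine bond of 9, and the primary radical at C3 is reduced again to an alkylsamarium (trivalent samarium) that adds to the ketone carbon C4; the alternative order through the ketyl leads to the same bond. The closest known reaction type is the SmI2-promoted intramolecular Barbier cyclisation of ω-iodoalkyl ketones to cyclopentanols. The C3–C4 bond closes the cyclopentane in the 5-exo-trig mode, the carbonyl oxygen staying outside the ring. The one new stereocentre, C4, is controlled by a six-membered chelate in which trivalent samarium bridges the carbonyl oxygen and the benzyloxy oxygen on C7: the oxygen is held syn to the C5–C7 bond while the tether reaches C4 from the side of C1, so the hydroxyl forms cis to C7 and the methyl trans, which is (R) at C4. The step needs this facial selectivity and a preference for iodide reduction over ketone reduction or pinacol coupling; the first is secured by the benzyl ether (a good donor where a silyl ether would not chelate) and by leaving out HMPA, which would saturate the metal and turn the samarium-bound oxygen into the bulky group that avoids C7, the second by the primary iodide and the iron catalyst, which let the reduction begin at −78 °C. The anti relation of C1 and C5 is already in the chain and both centres lie on the forming ring, so nothing else has to be selected. The medium is aprotic and close to neutral, so C5 is not epimerised and benzyloxide is not eliminated, and the product rests as a samarium alkoxide until work-up.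

Step 7
Reactants: 10 (1R,2R,3R)-2-[(benzyloxy)methyl]-3-(2-methoxypropan-2-yl)-1-methylcyclopentan-1-ol
Product: 11 {[(1R,2R,3R)-2-[(benzyloxy)methyl]-3-(2-methoxypropan-2-yl)-1-methylcyclopentyl]oxy}triethylsilane
Conditions: TESOTf, 2,6-lutidine, CH2Cl2, −78 → 0 °C
Reagents that add atoms: triethylsilyl trifluoromethanesulfonate, CC[Si](CC)(CC)OS(=O)(=O)C(F)(F)F
Why: Silyl triflate silylation of a hindered tertiary alcohol; the ether masks the C4 oxygen before C7 becomes a carbonyl carbon and so closes the retro-aldol channel in the steps that follow.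

Step 8
Reactants: 11 {[(1R,2R,3R)-2-[(benzyloxy)methyl]-3-(2-methoxypropan-2-yl)-1-methylcyclopentyl]oxy}triethylsilane
Product: 12 [(1R,2R,5R)-5-(2-methoxypropan-2-yl)-2-methyl-2-[(triethylsilyl)oxy]cyclopentyl]methanol
Conditions: H2 (1 atm), 10% Pd/C, EtOAc, rt
Reagents that add atoms: none
Why: Hydrogenolysis of a benzyl ether at a stage where no alkene is present; in ethyl acetate the triethylsilyl ether and the tertiary methyl ether are inert.

Step 9
Reactants: 12 [(1R,2R,5R)-5-(2-methoxypropan-2-yl)-2-methyl-2-[(triethylsilyl)oxy]cyclopentyl]methanol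
Product: 13 (1S,2R,5R)-5-(2-methoxypropan-2-yl)-2-methyl-2-[(triethylsilyl)oxy]cyclopentane-1-carbaldehyde
Conditions: Dess–Martin periodinane, NaHCO3, CH2Cl2, 0 °C → rt
Reagents that add atoms: none
Why: Buffered hypervalent-iodine oxidation of a primary alcohol stops at the aldehyde; C5 already has its preferred orientation trans to the CMe2OMe group, so the α-centre has no drive to epimerise.

Step 10
Reactants: 13 (1S,2R,5R)-5-(2-methoxypropan-2-yl)-2-methyl-2-[(triethylsilyl)oxy]cyclopentane-1-carbaldehyde; 14 triethyl 3-methyl-4-phosphonocrotonate (ethyl (2E)-4-(diethoxyphosphoryl)-3-methylbut-2-enoate)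
Product: 16 ethyl (2E,4E)-5-[(1S,2R,5R)-5-(2-methoxypropan-2-yl)-2-methyl-2-[(triethylsilyl)oxy]cyclopentyl]-3-methylpenta-2,4-dienoate, via lithiated phosphonate 15 (not isolated)
Conditions: 14 (1.3 equiv), LiN(SiMe3)2 (1.25 equiv), THF, −78 °C; then 13, −78 → 0 °C
Reagents that add atoms: none
Why: Vinylogous Horner–Wadsworth–Emmons olefination; the stabilised anion gives the E alkene at C7=C8 and brings in C9=C10 as E, and it adds to the aldehyde faster than it can deprotonate the hindered α-position, so the β-silyloxy group is not eliminated.

Step 11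
Reactants: 16 ethyl (2E,4E)-5-[(1S,2R,5R)-5-(2-methoxypropan-2-yl)-2-methyl-2-[(triethylsilyl)oxy]cyclopentyl]-3-methylpenta-2,4-dienoate
Product: 17 (2E,4E)-5-[(1S,2R,5R)-5-(2-methoxypropan-2-yl)-2-methyl-2-[(triethylsilyl)oxy]cyclopentyl]-3-methylpenta-2,4-dien-1-ol
Conditions: DIBAL-H (2.5 equiv), CH2Cl2, −78 °C; aq potassium sodium tartrate
Reagents that add atoms: none
Why: 1,2-Reduction of a conjugated ester to the allylic alcohol by an aluminium hydride, without conjugate reduction and without effect on the silyl or methyl ether.

Step 12
Reactants: 17 (2E,4E)-5-[(1S,2R,5R)-5-(2-methoxypropan-2-yl)-2-methyl-2-[(triethylsilyl)oxy]cyclopentyl]-3-methylpenta-2,4-dien-1-ol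
Product: 18 (2E,4E)-5-[(1S,2R,5R)-5-(2-methoxypropan-2-yl)-2-methyl-2-[(triethylsilyl)oxy]cyclopentyl]-3-methylpenta-2,4-dienal
Conditions: MnO2 (activated, 15 equiv), CH2Cl2, rt
Reagents that add atoms: none
Why: Selective oxidation of an allylic alcohol on manganese dioxide, neutral and without isomerisation of the dienal.

Step 13
Reactants: 19 pseudoionone ((3E,5E)-6,10-dimethylundeca-3,5,9-trien-2-one)
Product: 20 (4E,6E)-3,7,11-trimethyldodeca-1,4,6,10-tetraen-3-ol (racemic)
Conditions: CH2=CHMgBr, THF, −20 → 0 °C
Reagents that add atoms: vinylmagnesium bromide, C=C[Mg]Br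
Why: 1,2-Addition of a vinyl Grignard reagent to the dienone carbonyl; the carbinol centre disappears in the next step, so its configuration is of no account.

Step 14
Reactants: 20 (4E,6E)-3,7,11-trimethyldodeca-1,4,6,10-tetraen-3-ol
Product: 21 [(2E,4E,6E)-3,7,11-trimethyldodeca-2,4,6,10-tetraen-1-yl]triphenylphosphonium bromide
Conditions: PPh3·HBr, MeOH, 0 °C → rt; crystallisation of the 2E salt
Reagents that add atoms: triphenylphosphine hydrobromide, [Br-].c1ccccc1[PH+](c1ccccc1)c1ccccc1
Why: Acid-induced ionisation of the tertiary bis-allylic alcohol and capture of the delocalised cation by triphenylphosphine at the primary terminus (allylic transposition), the standard entry to polyenyl Wittig salts.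

Step 15
Reactants: 21 [(2E,4E,6E)-3,7,11-trimethyldodeca-2,4,6,10-tetraen-1-yl]triphenylphosphonium bromide; 22 (2E,4E,6E)-2,7-dimethylocta-2,4,6-trienedial
Product: 24 (2E,4E,6E,8E,10E,12E,14E)-2,7,11,15,19-pentamethylicosa-2,4,6,8,10,12,14,18-octaenal, via the C15 ylide 23 (not isolated)
Conditions: 21, NaN(SiMe3)2 (1.0 equiv), THF, −78 °C; added to 22 (3 equiv), THF, −78 → 0 °C; then heptane, 80 °C
Reagents that add atoms: none
Why: Wittig olefination of one formyl group of the symmetrical dialdehyde, with the ylide as the limiting partner so that the second, now less electrophilic aldehyde survives; heating equilibrates the hindered Z isomer at the new C11'=C12' bond to E.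

Step 16
Reactants: 24 (2E,4E,6E,8E,10E,12E,14E)-2,7,11,15,19-pentamethylicosa-2,4,6,8,10,12,14,18-octaenal
Product: 25 (2E,4E,6E,8E,10E,12E,14E)-2,7,11,15,19-pentamethylicosa-2,4,6,8,10,12,14,18-octaen-1-ol
Conditions: NaBH4, EtOH–THF, 0 °C
Reagents that add atoms: none
Why: Borohydride reduction of a polyenal is a clean 1,2-reduction.

Step 17
Reactants: 25 (2E,4E,6E,8E,10E,12E,14E)-2,7,11,15,19-pentamethylicosa-2,4,6,8,10,12,14,18-octaen-1-ol
Product: 26 [(2E,4E,6E,8E,10E,12E,14E)-2,7,11,15,19-pentamethylicosa-2,4,6,8,10,12,14,18-octaen-1-yl]triphenylphosphonium bromide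
Conditions: PPh3·HBr, MeOH–CH2Cl2, 0 °C → rt
Reagents that add atoms: triphenylphosphine hydrobromide, [Br-].c1ccccc1[PH+](c1ccccc1)c1ccccc1
Why: The polyenyl alcohol ionises readily and triphenylphosphine is expected to add at the primary terminus, which keeps the full conjugation; this is the usual conversion of apo-carotenols into Wittig salts.

Step 18
Reactants: 26 [(2E,4E,6E,8E,10E,12E,14E)-2,7,11,15,19-pentamethylicosa-2,4,6,8,10,12,14,18-octaen-1-yl]triphenylphosphonium bromide; 18 (2E,4E)-5-[(1S,2R,5R)-5-(2-methoxypropan-2-yl)-2-methyl-2-[(triethylsilyl)oxy]cyclopentyl]-3-methylpenta-2,4-dienal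
Product: 28 triethyl{[(1R,2S,3R)-2-[(1E,3E,5E,7E,9E,11E,13E,15E,17E,19E)-3,7,12,16,20,24-hexamethylpentacosa-1,3,5,7,9,11,13,15,17,19,23-undecaen-1-yl]-3-(2-methoxypropan-2-yl)-1-methylcyclopentyl]oxy}silane, via the C25 ylide 27 (not isolated)
Conditions: 26 (1.2 equiv), NaN(SiMe3)2 (1.15 equiv), THF, −78 °C; then 18, −78 °C → rt; then heptane, 80 °C, argon, dark
Reagents that add atoms: none
Why: Wittig olefination of a polyenal with a polyenyl ylide, the classical union of carotenoid halves; the hindered (11Z) isomer formed beside the E isomer should equilibrate thermally to the all-E chain, and the ring stereocentres are remote from the reacting carbons.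

Step 19
Reactants: 28 triethylsilyl ether of the target
Product: 29 CNP0380368.2, (1R,2S,3R)-2-[(1E,3E,5E,7E,9E,11E,13E,15E,17E,19E)-3,7,12,16,20,24-hexamethylpentacosa-1,3,5,7,9,11,13,15,17,19,23-undecaen-1-yl]-3-(2-methoxypropan-2-yl)-1-methylcyclopentan-1-ol
Conditions: Bu4NF (2 equiv), THF, 0 °C → rt, argon, dark
Reagents that add atoms: none
Why: Fluoride cleavage of a triethylsilyl ether is neutral towards the polyene and the tertiary methyl ether, and with no carbonyl group left the free tertiary alcohol has no retro-aldol path.

## Compound list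

1 | 5,6-dihydro-2H-pyran-2-one | O=C1C=CCCO1 | starting material
2 | isopropenylboronic acid pinacol ester | CC(=C)B1OC(C)(C)C(C)(C)O1 | starting material
3 | (R)-4-(prop-1-en-2-yl)tetrahydro-2H-pyran-2-one | CC(=C)[C@@H]1CCOC(=O)C1 | intermediate
4 | {2-methoxy-2-[(4R)-2-oxooxan-4-yl]propyl}mercury acetate (both epimers at the methoxy-bearing carbon) | COC(C)(C[Hg]OC(C)=O)[C@@H]1CCOC(=O)C1 | intermediate (not isolated)
5 | (R)-4-(2-methoxypropan-2-yl)tetrahydro-2H-pyran-2-one | COC(C)(C)[C@@H]1CCOC(=O)C1 | intermediate
6 | lithium (R)-4-(2-methoxypropan-2-yl)-5,6-dihydro-4H-pyran-2-olate | [Li+].COC(C)(C)[C@@H]1CCOC([O-])=C1 | intermediate (not isolated)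
7 | (3R,4R)-3-[(benzyloxy)methyl]-4-(2-methoxypropan-2-yl)tetrahydro-2H-pyran-2-one | COC(C)(C)[C@@H]1CCOC(=O)[C@H]1COCc1ccccc1 | intermediate
8 | (3R,4R)-3-[(benzyloxy)methyl]-6-hydroxy-4-(2-methoxypropan-2-yl)hexan-2-one | COC(C)(C)[C@H](CCO)[C@H](COCc1ccccc1)C(C)=O | intermediate
9 | (3R,4R)-3-[(benzyloxy)methyl]-6-iodo-4-(2-methoxypropan-2-yl)hexan-2-one | COC(C)(C)[C@H](CCI)[C@H](COCc1ccccc1)C(C)=O | intermediate
10 | (1R,2R,3R)-2-[(benzyloxy)methyl]-3-(2-methoxypropan-2-yl)-1-methylcyclopentan-1-ol | COC(C)(C)[C@@H]1CC[C@@](C)(O)[C@H]1COCc1ccccc1 | intermediate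
11 | {[(1R,2R,3R)-2-[(benzyloxy)methyl]-3-(2-methoxypropan-2-yl)-1-methylcyclopentyl]oxy}triethylsilane | COC(C)(C)[C@@H]1CC[C@@](C)(O[Si](CC)(CC)CC)[C@H]1COCc1ccccc1 | intermediate
12 | [(1R,2R,5R)-5-(2-methoxypropan-2-yl)-2-methyl-2-[(triethylsilyl)oxy]cyclopentyl]methanol | COC(C)(C)[C@@H]1CC[C@@](C)(O[Si](CC)(CC)CC)[C@H]1CO | intermediate
13 | (1S,2R,5R)-5-(2-methoxypropan-2-yl)-2-methyl-2-[(triethylsilyl)oxy]cyclopentane-1-carbaldehyde | COC(C)(C)[C@@H]1CC[C@@](C)(O[Si](CC)(CC)CC)[C@H]1C=O | intermediate
14 | triethyl 3-methyl-4-phosphonocrotonate | CCOC(=O)/C=C(\C)CP(=O)(OCC)OCC | starting material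
15 | lithium salt of 14 (delocalised anion) | [Li+].CCOC(=O)C=C(C)[CH-]P(=O)(OCC)OCC | intermediate (not isolated)
16 | ethyl (2E,4E)-5-[(1S,2R,5R)-5-(2-methoxypropan-2-yl)-2-methyl-2-[(triethylsilyl)oxy]cyclopentyl]-3-methylpenta-2,4-dienoate | COC(C)(C)[C@@H]1CC[C@@](C)(O[Si](CC)(CC)CC)[C@H]1/C=C/C(C)=C/C(=O)OCC | intermediate
17 | (2E,4E)-5-[(1S,2R,5R)-5-(2-methoxypropan-2-yl)-2-methyl-2-[(triethylsilyl)oxy]cyclopentyl]-3-methylpenta-2,4-dien-1-ol | COC(C)(C)[C@@H]1CC[C@@](C)(O[Si](CC)(CC)CC)[C@H]1/C=C/C(C)=C/CO | intermediate
18 | (2E,4E)-5-[(1S,2R,5R)-5-(2-methoxypropan-2-yl)-2-methyl-2-[(triethylsilyl)oxy]cyclopentyl]-3-methylpenta-2,4-dienal | COC(C)(C)[C@@H]1CC[C@@](C)(O[Si](CC)(CC)CC)[C@H]1/C=C/C(C)=C/C=O | intermediate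
19 | pseudoionone, (3E,5E)-6,10-dimethylundeca-3,5,9-trien-2-one | CC(=O)/C=C/C=C(\C)CCC=C(C)C | starting material
20 | (4E,6E)-3,7,11-trimethyldodeca-1,4,6,10-tetraen-3-ol (racemic) | C=CC(C)(O)/C=C/C=C(\C)CCC=C(C)C | intermediate
21 | [(2E,4E,6E)-3,7,11-trimethyldodeca-2,4,6,10-tetraen-1-yl]triphenylphosphonium bromide | [Br-].c1ccccc1[P+](c1ccccc1)(c1ccccc1)C/C=C(C)/C=C/C=C(\C)CCC=C(C)C | intermediate
22 | (2E,4E,6E)-2,7-dimethylocta-2,4,6-trienedial | O=C/C(C)=C/C=C/C=C(\C)C=O | starting material
23 | triphenyl[(2E,4E,6E)-3,7,11-trimethyldodeca-2,4,6,10-tetraen-1-ylidene]phosphorane | c1ccccc1P(c1ccccc1)(c1ccccc1)=C/C=C(C)/C=C/C=C(\C)CCC=C(C)C | intermediate (not isolated)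
24 | (2E,4E,6E,8E,10E,12E,14E)-2,7,11,15,19-pentamethylicosa-2,4,6,8,10,12,14,18-octaenal | O=C/C(C)=C/C=C/C=C(C)/C=C/C=C(C)/C=C/C=C(\C)CCC=C(C)C | intermediate
25 | (2E,4E,6E,8E,10E,12E,14E)-2,7,11,15,19-pentamethylicosa-2,4,6,8,10,12,14,18-octaen-1-ol | OC/C(C)=C/C=C/C=C(C)/C=C/C=C(C)/C=C/C=C(\C)CCC=C(C)C | intermediate
26 | [(2E,4E,6E,8E,10E,12E,14E)-2,7,11,15,19-pentamethylicosa-2,4,6,8,10,12,14,18-octaen-1-yl]triphenylphosphonium bromide | [Br-].c1ccccc1[P+](c1ccccc1)(c1ccccc1)C/C(C)=C/C=C/C=C(C)/C=C/C=C(C)/C=C/C=C(\C)CCC=C(C)C | intermediate
27 | triphenyl[(2E,4E,6E,8E,10E,12E,14E)-2,7,11,15,19-pentamethylicosa-2,4,6,8,10,12,14,18-octaen-1-ylidene]phosphorane | c1ccccc1P(c1ccccc1)(c1ccccc1)=C/C(C)=C/C=C/C=C(C)/C=C/C=C(C)/C=C/C=C(\C)CCC=C(C)C | intermediate (not isolated)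
28 | triethylsilyl ether of 29 (ring 1R,2S,3R; chain all-E) | COC(C)(C)[C@@H]1CC[C@@](C)(O[Si](CC)(CC)CC)[C@H]1/C=C/C(C)=C/C=C/C(C)=C/C=C/C=C(C)/C=C/C=C(C)/C=C/C=C(\C)CCC=C(C)C | intermediate
29 | CNP0380368.2, (1R,2S,3R)-2-[(1E,3E,5E,7E,9E,11E,13E,15E,17E,19E)-3,7,12,16,20,24-hexamethylpentacosa-1,3,5,7,9,11,13,15,17,19,23-undecaen-1-yl]-3-(2-methoxypropan-2-yl)-1-methylcyclopentan-1-ol | COC(C)(C)[C@@H]1CC[C@@](C)(O)[C@H]1/C=C/C(C)=C/C=C/C(C)=C/C=C/C=C(C)/C=C/C=C(C)/C=C/C=C(\C)CCC=C(C)C | target

## Step count and least certain steps

Total step count: 19. Longest linear sequence: 14 steps (steps 1 to 12, 18 and 19, from 1). The C25 branch (steps 13 to 17) has five steps before the union.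

**Step 6 (key step).**
- Most likely failure: loss of facial selectivity at C4. If the chelate is not maintained, the samarium-bound oxygen becomes the larger group and turns away from C7, which gives the C4 epimer. Simple reduction of the iodide, or of the ketone, is the second risk.
- Fallback: it sets out from lactone 7 and returns at 10, keeping C3–C4 as the ring-closing bond but setting C4 by addition to a ring ketone.
- Aminolysis with Me(MeO)NH·HCl and AlMe3 (CH2Cl2, 0 °C) gives the hydroxy Weinreb amide (2R,3R)-2-[(benzyloxy)methyl]-5-hydroxy-N-methoxy-3-(2-methoxypropan-2-yl)-N-methylpentanamide F1.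
- I2, PPh3 and imidazole give the iodo Weinreb amide F2.
- t-BuLi (2.1 equiv, Et2O–pentane, −100 → −78 °C) effects iodine–lithium exchange, and the alkyllithium acylates the amide intramolecularly to the cyclopentanone (2R,3R)-2-[(benzyloxy)methyl]-3-(2-methoxypropan-2-yl)cyclopentan-1-one F3.
- MeMgBr with CeCl3 (THF, −78 °C) is then expected to add from the face opposite the C5 substituent, which places the hydroxyl cis to C7 and gives 10. This selectivity would have to be confirmed, since the C1 substituent lies on the attacked face.

**Step 1.**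
- Most likely failure: slow transmetalation of the 1,1-disubstituted alkenylboronate, so that protodeboronation and base-induced opening of the lactone outrun the addition, or an enantioselectivity below what the later steps can carry.
- Fallback: it draws on the chiral pool. It sets out not from a compound of the route but from commercial (R)-(+)-α-terpineol F4 and returns at 5, so it replaces steps 1 and 2 together.
- O-Methylation (KH, MeI, THF) gives (R)-4-(2-methoxypropan-2-yl)-1-methylcyclohex-1-ene F5.
- Ozonolysis (O3, CH2Cl2–MeOH, −78 °C; Me2S) gives the keto aldehyde (R)-3-(2-methoxypropan-2-yl)-6-oxoheptanal F6.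
- Pinnick oxidation (NaClO2, NaH2PO4, 2-methylbut-2-ene) gives the keto acid (R)-3-(2-methoxypropan-2-yl)-6-oxoheptanoic acid F7.
- Baeyer–Villiger oxidation of the methyl ketone (CF3CO3H, Na2HPO4, CH2Cl2, 0 °C), in which the primary alkyl group migrates in preference to methyl, gives the acetoxy acid (R)-5-acetoxy-3-(2-methoxypropan-2-yl)pentanoic acid F8.
- Methanolysis of the acetate (K2CO3, MeOH) and acidification close the lactone 5. The terpineol stereocentre becomes C1 without being touched.

**Step 2.**
- Most likely failure: participation of the lactone carbonyl oxygen in opening the mercurinium ion, and reduction or hydrolysis of the lactone during the basic borohydride stage.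
- Fallback: from 3 to 5 by cohalogenation and radical reduction, which removes the basic hydride stage. N-Bromosuccinimide in MeOH (0 °C) gives the bromo ether (4R)-4-(1-bromo-2-methoxypropan-2-yl)tetrahydro-2H-pyran-2-one F9, and Bu3SnH with azobisisobutyronitrile (toluene, 80 °C) removes the bromine to give 5.

**Step 4.**
- Most likely failure: collapse of the tetrahedral intermediate before the quench, leading to a second methyl addition, or enolisation of the lactone with return of 7.
- Fallback: from 7 to 8 without a carbanion. Methylenation with Cp2TiMe2 (toluene, 65 °C, dark; Petasis methylenation) gives the enol ether (3R,4R)-3-[(benzyloxy)methyl]-4-(2-methoxypropan-2-yl)-2-methylideneoxane F10, and mild hydration (aq oxalic acid, THF, 0 °C) gives 8.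

**Step 18.**
- Most likely failure: a low E share at C11=C12 with incomplete thermal equilibration, together with oxidative or base-induced decay of the long ylide 27 and of the product polyene.
- Fallback: it reverses the polarity of the union, sets out from 17 and 24 and returns at 28; it also makes steps 16 and 17 unnecessary.
- Mitsunobu reaction of 17 with 2-mercaptobenzothiazole (PPh3, diisopropyl azodicarboxylate, THF, 0 °C) gives the sulfide 2-{[(2E,4E)-5-[(1S,2R,5R)-5-(2-methoxypropan-2-yl)-2-methyl-2-[(triethylsilyl)oxy]cyclopentyl]-3-methylpenta-2,4-dien-1-yl]sulfanyl}-1,3-benzothiazole F11.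
- Oxidation ((NH4)6Mo7O24 (cat.), H2O2, EtOH, 0 °C) gives the sulfone F12.
- Julia–Kocienski olefination of F12 with 24 (NaN(SiMe3)2, THF, −78 °C), followed by the same thermal equilibration, gives 28.

## Further compounds

F1 | step 6 | (2R,3R)-2-[(benzyloxy)methyl]-5-hydroxy-N-methoxy-3-(2-methoxypropan-2-yl)-N-methylpentanamide | COC(C)(C)[C@H](CCO)[C@H](COCc1ccccc1)C(=O)N(C)OC
F2 | step 6 | (2R,3R)-2-[(benzyloxy)methyl]-5-iodo-N-methoxy-3-(2-methoxypropan-2-yl)-N-methylpentanamide | COC(C)(C)[C@H](CCI)[C@H](COCc1ccccc1)C(=O)N(C)OC
F3 | step 6 | (2R,3R)-2-[(benzyloxy)methyl]-3-(2-methoxypropan-2-yl)cyclopentan-1-one | COC(C)(C)[C@@H]1CCC(=O)[C@H]1COCc1ccccc1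
F4 | step 1 | (R)-(+)-α-terpineol | CC1=CC[C@@H](CC1)C(C)(C)O
F5 | step 1 | (R)-4-(2-methoxypropan-2-yl)-1-methylcyclohex-1-ene | CC1=CC[C@@H](CC1)C(C)(C)OC
F6 | step 1 | (R)-3-(2-methoxypropan-2-yl)-6-oxoheptanal | COC(C)(C)[C@H](CCC(C)=O)CC=O
F7 | step 1 | (R)-3-(2-methoxypropan-2-yl)-6-oxoheptanoic acid | COC(C)(C)[C@H](CCC(C)=O)CC(=O)O
F8 | step 1 | (R)-5-acetoxy-3-(2-methoxypropan-2-yl)pentanoic acid | COC(C)(C)[C@H](CCOC(C)=O)CC(=O)O
F9 | step 2 | (4R)-4-(1-bromo-2-methoxypropan-2-yl)tetrahydro-2H-pyran-2-one | COC(C)(CBr)[C@@H]1CCOC(=O)C1
F10 | step 4 | (3R,4R)-3-[(benzyloxy)methyl]-4-(2-methoxypropan-2-yl)-2-methylideneoxane | COC(C)(C)[C@@H]1CCOC(=C)[C@H]1COCc1ccccc1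
F11 | step 18 | 2-{[(2E,4E)-5-[(1S,2R,5R)-5-(2-methoxypropan-2-yl)-2-methyl-2-[(triethylsilyl)oxy]cyclopentyl]-3-methylpenta-2,4-dien-1-yl]sulfanyl}-1,3-benzothiazole | COC(C)(C)[C@@H]1CC[C@@](C)(O[Si](CC)(CC)CC)[C@H]1/C=C/C(C)=C/CSc1nc2ccccc2s1
F12 | step 18 | 2-{[(2E,4E)-5-[(1S,2R,5R)-5-(2-methoxypropan-2-yl)-2-methyl-2-[(triethylsilyl)oxy]cyclopentyl]-3-methylpenta-2,4-dien-1-yl]sulfonyl}-1,3-benzothiazole | COC(C)(C)[C@@H]1CC[C@@](C)(O[Si](CC)(CC)CC)[C@H]1/C=C/C(C)=C/CS(=O)(=O)c1nc2ccccc2s1
A1 | alternative 1 | (R)-3-(2-methoxypropan-2-yl)-6-oxoheptanoic acid | COC(C)(C)[C@H](CCC(C)=O)CC(=O)O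
A2 | alternative 1 | cis-fused 2-(2-methoxypropan-2-yl)-5-methyl-6-oxabicyclo[3.2.0]heptan-7-one, side chain anti to the lactone | COC(C)(C)[C@@H]1CC[C@@]2(C)OC(=O)[C@@H]12
A3 | alternative 2 | 6-{[(tert-butyldimethylsilyl)oxy]methyl}-2,2,5-trimethyl-5-[(triethylsilyl)oxy]cyclohexyl methanesulfonate, mesylate trans to the silyloxymethyl arm | [C@@H]1(OS(C)(=O)=O)C(C)(C)CC[C@@](C)(O[Si](CC)(CC)CC)[C@H]1CO[Si](C)(C)C(C)(C)C
A4 | alternative 2 | bis-silyl ether of 2-(hydroxymethyl)-3-(2-methoxypropan-2-yl)-1-methylcyclopentan-1-ol | COC(C)(C)[C@@H]1CC[C@@](C)(O[Si](CC)(CC)CC)[C@H]1CO[Si](C)(C)C(C)(C)C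
A5 | alternative 3 | 2-[(E)-2-iodoethenyl]-3-methyl-3-(4-methylpent-3-en-1-yl)oxirane, iodovinyl group cis to the alkenyl chain | CC(C)=CCC[C@@]1(C)O[C@H]1/C=C/I
A6 | alternative 3 | 2-[(E)-2-iodoethenyl]-3-(2-methoxypropan-2-yl)-1-methylcyclopentan-1-ol | COC(C)(C)[C@@H]1CC[C@@](C)(O)[C@H]1/C=C/I
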